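Both pyranone rings are cut at O1–C8a. O1 links the stereogenic benzylic C2 to C8a of ring A, the carbon para to the C6–C6'' axis. Ring C can therefore be closed from the aryl side of the oxygen while the C2–O bond stays untouched. One twofold copper-catalysed intramolecular O-arylation closes both rings C with retention at C2 and C2'', and the halogen site excludes 8-linked isomers. The precursor is a 4,4'-dibromobiphenyl bearing two (S)-3-aryl-3-hydroxypropyl chains next to the bromines. C4 is kept as a carbinol through this basic step, which shuts off retro-aldol cleavage, dehydration and ring-opening racemisation, and it is oxidised afterwards.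

Key step: step 12

Assumption: only C2 and C2'' are defined in the target. The hindered C6–C6'' axis is left open, so rotamers about it are carried together and both answer to the drawn structure.

Design remarks
- Alkyllithiums would attack the C–Br bonds, and lithium amides tend to deprotonate beside bromine (aryne formation, halogen migration). Both aryl–metal species are therefore made by iodine–magnesium exchange on iodides placed by electrophilic iodination.
- The side chain is joined as an aldehyde. A di-ortho-substituted arylmagnesium adds to an aldehyde at temperatures where an ortho-bromo organometallic is still stable, whereas an amide would need warming.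
- The precursor and product of the key step keep the carbon–oxygen skeleton of the bis(β-hydroxy ketone) and of the biflavanone. Only the oxidation level at C4/C4'' differs, and one mild oxidation restores it.

**Biaryl core**

Step 1
Reactants: 1 5-bromoresorcinol
Product: 2 5-bromo-2-iodobenzene-1,3-diol
Conditions: I2 (1.05 equiv), NaHCO3, H2O/THF, 0 °C → rt
Reagents that add atoms: iodine, II
Why: Electrophilic aromatic iodination of the resorcinol monoanion in aqueous bicarbonate goes to the carbon between the two hydroxyls, as it does with resorcinol itself, and the two alternative positions are additionally shielded by the neighbouring bromine.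

Step 2
Reactants: 2 5-bromo-2-iodobenzene-1,3-diol
Product: 3 5-bromo-2-iodo-1,3-bis(methoxymethoxy)benzene
Conditions: MOMCl (2.6 equiv), iPr2NEt, CH2Cl2, 0 °C → rt
Reagents that add atoms: chloromethyl methyl ether, COCCl
Why: Williamson-type O-alkylation of both acidic phenols with a reactive α-chloro ether should give base-stable acetals that chelate magnesium in the next step.

Step 3
Reactants: 3 5-bromo-2-iodo-1,3-bis(methoxymethoxy)benzene (two molecules)
Product: 6 4,4'-dibromo-2,2',6,6'-tetrakis(methoxymethoxy)biphenyl, via arylmagnesium chloride 4 (not isolated), via chloromagnesium diarylcuprate 5 (not isolated)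
Conditions: iPrMgCl·LiCl (1.05 equiv), THF, −20 °C; CuCl·2LiCl (0.5 equiv), −50 °C; chloranil (0.6 equiv), −78 °C → rt
Reagents that add atoms: none
Why: Iodine–magnesium exchange is far faster at the doubly chelated C–I than at C–Br, and two-electron oxidation of the homocuprate triggers C–C reductive elimination from trivalent copper (oxidative cuprate homocoupling), a reaction type established for biaryls with four ortho oxygen substituents and tolerant of aryl bromides at low temperature.

Step 4
Reactants: 6 4,4'-dibromo-2,2',6,6'-tetrakis(methoxymethoxy)biphenyl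
Product: 7 4,4'-dibromo-3,3'-diiodo-2,2',6,6'-tetrakis(methoxymethoxy)biphenyl
Conditions: N-iodosuccinimide (2.1 equiv), MeCN, rt → 40 °C, dark
Reagents that add atoms: N-iodosuccinimide, O=C1CCC(=O)N1I
Why: Neutral electrophilic aromatic iodination meets only one kind of C–H, ortho and para to the ether oxygens, and the first iodine tempers and crowds its own ring so that the second should enter the other ring, giving 7 as a racemate about the now stereogenic axis.

**Side chain**

Step 5
Reactants: 8 4-hydroxyacetophenone
Product: 9 4'-(methoxymethoxy)acetophenone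
Conditions: MOMCl (1.3 equiv), iPr2NEt, CH2Cl2, 0 °C → rt
Reagents that add atoms: chloromethyl methyl ether, COCCl
Why: Williamson-type O-alkylation of the phenol masks the only acidic proton before the enolate chemistry.

Step 6
Reactants: 9 4'-(methoxymethoxy)acetophenone; 10 diethyl carbonate
Product: 11 ethyl 3-[4-(methoxymethoxy)phenyl]-3-oxopropanoate
Conditions: NaH (2.2 equiv), THF, reflux; then AcOH, 0 °C
Reagents that add atoms: none
Why: Crossed Claisen condensation of the methyl ketone enolate with a non-enolisable carbonate is driven to completion by deprotonation of the β-keto ester formed.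

Step 7
Reactants: 11 ethyl 3-[4-(methoxymethoxy)phenyl]-3-oxopropanoate
Product: 12 ethyl (3S)-3-hydroxy-3-[4-(methoxymethoxy)phenyl]propanoate
Conditions: RuCl(p-cymene)[(S,S)-TsDPEN] (1 mol %), HCO2H/Et3N 5:2, 30 °C
Reagents that add atoms: none
Why: In the Noyori–Ikariya asymmetric transfer hydrogenation the (S,S)-TsDPEN ruthenium hydride attacks the ketone face fixed by the CH–π contact between cymene and the aryl group, which for aryl ketones gives the (S)-carbinol (O > aryl > CH2), and the buffered medium spares the MOM ether.

Step 8
Reactants: 12 ethyl (3S)-3-hydroxy-3-[4-(methoxymethoxy)phenyl]propanoate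
Product: 13 ethyl (3S)-3-(tert-butyldimethylsilyloxy)-3-[4-(methoxymethoxy)phenyl]propanoate
Conditions: TBSCl, imidazole, DMF, rt
Reagents that add atoms: tert-butyldimethylsilyl chloride, CC(C)(C)[Si](C)(C)Cl
Why: Imidazole-promoted O-silylation forms only an O–Si bond, so the stereocentre is untouched and the alcohol is masked against the organometallic step.

Step 9
Reactants: 13 ethyl (3S)-3-(tert-butyldimethylsilyloxy)-3-[4-(methoxymethoxy)phenyl]propanoate
Product: 14 (3S)-3-(tert-butyldimethylsilyloxy)-3-[4-(methoxymethoxy)phenyl]propanal
Conditions: iBu2AlH (1.05 equiv), CH2Cl2, −78 °C; aq potassium sodium tartrate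
Reagents that add atoms: none
Why: Partial ester reduction stops at the aluminium hemiacetal, which is stable at −78 °C and releases the aldehyde only on work-up, a standard operation for β-silyloxy esters.

**Union and endgame**

Step 10
Reactants: 7 4,4'-dibromo-3,3'-diiodo-2,2',6,6'-tetrakis(methoxymethoxy)biphenyl; 14 (3S)-3-(tert-butyldimethylsilyloxy)-3-[4-(methoxymethoxy)phenyl]propanal (two molecules)
Product: 16 (3S,3'S)-1,1'-[4,4'-dibromo-2,2',6,6'-tetrakis(methoxymethoxy)biphenyl-3,3'-diyl]bis{3-(tert-butyldimethylsilyloxy)-3-[4-(methoxymethoxy)phenyl]propan-1-ol}, via bis(arylmagnesium chloride) 15 (not isolated)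
Conditions: iPrMgCl·LiCl (2.2 equiv), THF, −40 °C; 14 (2.5 equiv), −40 → 0 °C
Reagents that add atoms: none
Why: Selective iodine–magnesium exchange beside bromine gives an arylmagnesium that resists aryne formation below 0 °C and undergoes Grignard 1,2-addition to the aldehyde; the new C4/C4'' carbinol centres form without control and are erased in step 13, C2/C2'' come unchanged from 14, and any minor enantiomer of 14 ends mainly in a separable (S,R) diastereomer (Horeau-type amplification).

Step 11
Reactants: 16 bis(silyl ether) diol
Product: 17 1,1'-[4,4'-dibromo-2,2',6,6'-tetrakis(methoxymethoxy)biphenyl-3,3'-diyl]bis{(3S)-3-[4-(methoxymethoxy)phenyl]propane-1,3-diol}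
Conditions: Bu4NF (3 equiv), THF, 0 °C → rt
Reagents that add atoms: none
Why: Fluoride-induced desilylation is safe here because no carbonyl is present, so the basic fluoride has neither an aldol nor an acidic α-proton to attack.

Step 12
Reactants: 17 bis(1,3-diol) dibromide
Product: 18 (2S,2''S)-4',4''',5,5'',7,7''-hexakis(methoxymethoxy)-6,6''-biflavan-4,4''-diol
Conditions: CuI (20 mol %), 3,4,7,8-tetramethyl-1,10-phenanthroline (40 mol %), Cs2CO3 (4 equiv), 4 Å MS, toluene (0.02 M), 100 °C, Ar
Reagents that add atoms: none
Why: Cs2CO3 and the ligated CuI turn the C2 carbinol into a monovalent copper alkoxide, which inserts into the neighbouring C8a–Br bond to give a seven-membered trivalent cupracycle, and C–O reductive elimination releases the chroman. The closest known reaction type is the copper-catalysed intramolecular Ullmann etherification of secondary alcohols with aryl bromides, which gives chromans and 2-arylchromans. Each ring C closes as a six-membered ring by ipso substitution at C8a (formally 6-exo), and the two closures are independent and remote from the crowded axis. No stereocentre is made: only O–H and C8a–Br bonds change, so C2 and C2'' stay S, and without a C4 carbonyl neither retro-aldol cleavage, E1cB dehydration nor base-induced opening of the product can scramble them. Selection between the two hydroxyls of each chain is secured by ring size, since the C4 oxygen could only form a four-membered ring and may instead guide copper to the bromide, and copper alkoxides resist β-hydride elimination, so the free carbinols should not be oxidised as they might be on palladium. C8a is meta to both ether oxygens and thus not deactivated by their donation, and its position para to the axis fixes the 6,6''-linkage.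

Step 13
Reactants: 18 hexa-MOM biflavan-4,4''-diol
Product: 19 (2S,2''S)-hexa-O-methoxymethylsuccedaneaflavanone
Conditions: Dess–Martin periodinane (3 equiv), NaHCO3, CH2Cl2, 0 °C → rt
Reagents that add atoms: none
Why: Bicarbonate-buffered Dess–Martin oxidation converts both benzylic carbinols to ketones without acid or base strong enough to ionise C4 or enolise the product, so all C4 epimers converge and C2/C2'' are untouched.

Step 14
Reactants: 19 (2S,2''S)-hexa-O-methoxymethylsuccedaneaflavanone
Product: 20 succedaneaflavanone
Conditions: HCl (ca. 2 M in MeOH), MeOH/THF, 35–40 °C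
Reagents that add atoms: none
Why: Acid-catalysed acetal exchange (methanolysis) removes all six MOM groups, and C2 should hold because opening of a flavanone runs through its enolate or phenoxide, which are absent in mildly warm acid.

**Compound list**

1 | 5-bromoresorcinol | Oc1cc(O)cc(Br)c1 | starting material
2 | 5-bromo-2-iodobenzene-1,3-diol | Oc1cc(Br)cc(O)c1I | intermediate
3 | 5-bromo-2-iodo-1,3-bis(methoxymethoxy)benzene | COCOc1cc(Br)cc(OCOC)c1I | intermediate
4 | [4-bromo-2,6-bis(methoxymethoxy)phenyl]magnesium chloride (not isolated) | COCOc1cc(Br)cc(OCOC)c1[Mg]Cl | intermediate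
5 | chloromagnesium bis[4-bromo-2,6-bis(methoxymethoxy)phenyl]cuprate (not isolated) | COCOc1cc(Br)cc(OCOC)c1[Cu-]c1c(OCOC)cc(Br)cc1OCOC.[Mg+]Cl | intermediate
6 | 4,4'-dibromo-2,2',6,6'-tetrakis(methoxymethoxy)biphenyl | COCOc1cc(Br)cc(OCOC)c1-c1c(OCOC)cc(Br)cc1OCOC | intermediate
7 | 4,4'-dibromo-3,3'-diiodo-2,2',6,6'-tetrakis(methoxymethoxy)biphenyl (racemic about the axis) | COCOc1cc(Br)c(I)c(OCOC)c1-c1c(OCOC)cc(Br)c(I)c1OCOC | intermediate
8 | 4-hydroxyacetophenone | CC(=O)c1ccc(O)cc1 | starting material
9 | 4'-(methoxymethoxy)acetophenone | CC(=O)c1ccc(OCOC)cc1 | intermediate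
10 | diethyl carbonate | CCOC(=O)OCC | starting material
11 | ethyl 3-[4-(methoxymethoxy)phenyl]-3-oxopropanoate | CCOC(=O)CC(=O)c1ccc(OCOC)cc1 | intermediate
12 | ethyl (3S)-3-hydroxy-3-[4-(methoxymethoxy)phenyl]propanoate | CCOC(=O)C[C@H](O)c1ccc(OCOC)cc1 | intermediate
13 | ethyl (3S)-3-(tert-butyldimethylsilyloxy)-3-[4-(methoxymethoxy)phenyl]propanoate | CCOC(=O)C[C@H](O[Si](C)(C)C(C)(C)C)c1ccc(OCOC)cc1 | intermediate
14 | (3S)-3-(tert-butyldimethylsilyloxy)-3-[4-(methoxymethoxy)phenyl]propanal | O=CC[C@H](O[Si](C)(C)C(C)(C)C)c1ccc(OCOC)cc1 | intermediate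
15 | [4,4'-dibromo-2,2',6,6'-tetrakis(methoxymethoxy)biphenyl-3,3'-diyl]bis(magnesium chloride) (not isolated) | COCOc1cc(Br)c([Mg]Cl)c(OCOC)c1-c1c(OCOC)cc(Br)c([Mg]Cl)c1OCOC | intermediate
16 | (3S,3'S)-bis(3-silyloxy-1-carbinol), epimers at the two ring A carbinol carbons and rotamers | OC(C[C@H](O[Si](C)(C)C(C)(C)C)c1ccc(OCOC)cc1)c1c(Br)cc(OCOC)c(-c2c(OCOC)cc(Br)c(C(O)C[C@H](O[Si](C)(C)C(C)(C)C)c3ccc(OCOC)cc3)c2OCOC)c1OCOC | intermediate
17 | (3S,3'S)-bis(1,3-diol) dibromide, precursor of the key step, epimers at the future C4/C4'' | OC(C[C@H](O)c1ccc(OCOC)cc1)c1c(Br)cc(OCOC)c(-c2c(OCOC)cc(Br)c(C(O)C[C@H](O)c3ccc(OCOC)cc3)c2OCOC)c1OCOC | intermediate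
18 | (2S,2''S)-4',4''',5,5'',7,7''-hexakis(methoxymethoxy)-6,6''-biflavan-4,4''-diol, epimers at C4/C4'' | OC1C[C@@H](c2ccc(OCOC)cc2)Oc2cc(OCOC)c(-c3c(OCOC)cc4c(c3OCOC)C(O)C[C@@H](c3ccc(OCOC)cc3)O4)c(OCOC)c21 | intermediate
19 | (2S,2''S)-hexa-O-methoxymethylsuccedaneaflavanone | O=C1C[C@@H](c2ccc(OCOC)cc2)Oc2cc(OCOC)c(-c3c(OCOC)cc4c(c3OCOC)C(=O)C[C@@H](c3ccc(OCOC)cc3)O4)c(OCOC)c21 | intermediate
20 | succedaneaflavanone, (2S,2''S)-6,6''-binaringenin | O=C1C[C@@H](c2ccc(O)cc2)Oc2cc(O)c(-c3c(O)cc4c(c3O)C(=O)C[C@@H](c3ccc(O)cc3)O4)c(O)c21 | target

Total step count: 14.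
Longest linear sequence: 10 steps (8 → 20, steps 5–14). The biaryl branch from 1 runs over 9 steps.

**Steps most likely to fail**

1. Step 12. The second ring closure may stall, bromine may be lost reductively, or the hot basic copper medium may dehydrogenate the carbinols.
   - The fallback sets out from 16 and comes back at 19. It inverts the order of oxidation and ring closure and changes the metal.
   - Compound 16 is oxidised with Dess–Martin periodinane/NaHCO3 to the (3S,3'S)-bis(β-silyloxy ketone) F1.
   - Pyridine-buffered HF·pyridine in THF at 0 °C desilylates it without base to the (3S,3'S)-bis(β-hydroxy ketone) dibromide F2.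
   - Pd(OAc)2, 2-(di-tert-butylphosphino)-1,1'-binaphthyl and K3PO4 in toluene at 50–60 °C then close both rings by Buchwald–Hartwig-type intramolecular etherification and give 19 directly. The ortho acyl group now speeds oxidative addition of zerovalent palladium, so a weak base and a low temperature may suffice.
   - The price is that an aldol and a flavanone are exposed to base, which is why this order is not the first choice.

2. Step 10. The hindered, basic arylmagnesium may deprotonate the aldehyde and set off β-elimination of silanolate instead of adding, or only one of the two sites may react.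
   - The fallback sets out from 7 and 9 and comes back at 17. It reverses the polarity of the bond formation.
   - Compound 15, made from 7 as before, is quenched with DMF, a small non-enolisable electrophile, to give 4,4'-dibromo-2,2',6,6'-tetrakis(methoxymethoxy)biphenyl-3,3'-dicarbaldehyde F3.
   - Ketone 9 is converted with LiN(iPr)2 in THF at −78 °C into lithium 1-[4-(methoxymethoxy)phenyl]ethenolate F4, which adds twice to F3 to give the bis-aldol F5. F5 has the carbinol at C4 and the ketone at C2, and its C4 epimers are immaterial.
   - Noyori–Ikariya transfer hydrogenation with RuCl(p-cymene)[(S,S)-TsDPEN] in HCO2H/Et3N then sets both (S)-carbinols under catalyst control and delivers 17. Steps 6–9 and 11 are no longer needed.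

3. Step 3. Reductive elimination to a biaryl with four ortho substituents may be slow, so that protonation or isopropylation of the aryl–copper species takes over.
   - The fallback sets out from 3 and comes back at 6 and makes no new compound (F0).
   - The iodide itself is homocoupled reductively in a classical Ullmann reaction on activated Cu powder in DMF at 110–130 °C. The C–I bond, flanked by two coordinating ether oxygens, should react ahead of C–Br.

Further compounds
F1 | step 12 | (3S,3'S)-1,1'-[4,4'-dibromo-2,2',6,6'-tetrakis(methoxymethoxy)biphenyl-3,3'-diyl]bis{3-(tert-butyldimethylsilyloxy)-3-[4-(methoxymethoxy)phenyl]propan-1-one} | O=C(C[C@H](O[Si](C)(C)C(C)(C)C)c1ccc(OCOC)cc1)c1c(Br)cc(OCOC)c(-c2c(OCOC)cc(Br)c(C(=O)C[C@H](O[Si](C)(C)C(C)(C)C)c3ccc(OCOC)cc3)c2OCOC)c1OCOC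
F2 | step 12 | (3S,3'S)-1,1'-[4,4'-dibromo-2,2',6,6'-tetrakis(methoxymethoxy)biphenyl-3,3'-diyl]bis{3-hydroxy-3-[4-(methoxymethoxy)phenyl]propan-1-one} | O=C(C[C@H](O)c1ccc(OCOC)cc1)c1c(Br)cc(OCOC)c(-c2c(OCOC)cc(Br)c(C(=O)C[C@H](O)c3ccc(OCOC)cc3)c2OCOC)c1OCOC
F3 | step 10 | 4,4'-dibromo-2,2',6,6'-tetrakis(methoxymethoxy)biphenyl-3,3'-dicarbaldehyde | COCOc1cc(Br)c(C=O)c(OCOC)c1-c1c(OCOC)cc(Br)c(C=O)c1OCOC
F4 | step 10 | lithium 1-[4-(methoxymethoxy)phenyl]ethenolate | [Li]OC(=C)c1ccc(OCOC)cc1
F5 | step 10 | 3,3'-[4,4'-dibromo-2,2',6,6'-tetrakis(methoxymethoxy)biphenyl-3,3'-diyl]bis{3-hydroxy-1-[4-(methoxymethoxy)phenyl]propan-1-one}, carbinol epimers | O=C(CC(O)c1c(Br)cc(OCOC)c(-c2c(OCOC)cc(Br)c(C(O)CC(=O)c3ccc(OCOC)cc3)c2OCOC)c1OCOC)c1ccc(OCOC)cc1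
F0 | step 3 | none | none
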